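# Proposed synthesis of (2R,3R)-2-(2,5-dihydroxy-4-methoxyphenyl)-3,5,6,7-tetramethoxychroman-4-one (19)

## Analysis of the target

Target 19 is a dihydroflavonol 3-O-methyl ether. Ring A is a benzene carrying methoxy groups at C5, C6 and C7 and a single hydrogen at C8. Ring C is the pyranone O1–C2–C3–C4–C4a–C8a. Ring B, attached at C2, is a 2,5-dihydroxy-4-methoxyphenyl group, a hydroquinone monomethyl ether. The two stereocentres are adjacent: C2 (aryl) and C3 (methoxy) are both R, which puts the two substituents trans and equatorial on the half-chair of ring C. That relative arrangement is the thermodynamically preferred one, so the real stereochemical problem is the absolute configuration. The sensitive points are C3 (α to the ketone), the benzylic C2–O1 bond (β to the ketone, prone to retro-oxa-Michael opening and C2 epimerisation under base), and the free hydroquinone of ring B, which oxidises in air. Seven oxygens must be told apart: five methyl ethers and two free phenols. The C3 methyl ether cannot be introduced with strong base once the C4 ketone exists. The strategy rests on the observation that O1–C2 and C3–C4 are the two bonds formed when a ring A ortho-quinone methide (C4=C4a–C8a=O1) adds to the C2=C3 double bond of a ring B styrene. The C3 oxygen is replaced by boron during that step so that the alkene has the right polarity.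

## Retrosynthetic reasoning

**19 from 18.** Only the two O–benzyl bonds on ring B are cut. The hydroquinone is the most oxidation-prone part of the molecule, so it is unmasked last. Benzyl ethers are chosen because they survive strong Brønsted acid, peroxide, hydride base and hypervalent iodine, and because the 4'-methyl ether next to them stays untouched on hydrogenolysis.

**18 from 17 and 16.** The C4 carbonyl is traced back to a C4 carbon bearing a hydroxyl (17) and before that a methoxy group (16). C4 is benzylic to a ring A that carries oxygen at both ortho positions and the para position, so its C–O bond ionises under mild acid and the methoxy group can be exchanged for hydroxyl. The gain is that 16 has no enolisable position and no β-aryloxy ketone, so the chemistry before it may use strong base.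

**16 from 15 and 14.** The C3–O bond is traced back to a C3–B bond. O-Methylation of the C3 alcohol 15 is placed before the ketone exists. The alcohol comes from boronic ester 14 by oxidation, which proceeds with retention, so the configuration at C3 is fixed at the stage of 14. Because boron ranks below carbon, the spatial arrangement that is (2R,3R) in 19 is named (2S,3S) in 14.

**14 from 4 and 11.** This is the key disconnection. It cuts O1–C2 and C3–C4 and removes ring C together with all three stereocentres. Acetal 4 supplies ring A, O1 and C4; on losing one methoxy group under acid it becomes cation 12, an O-protonated ortho-quinone methide. Alkenyl boronate 11 supplies C2, C3 and ring B. A 3-methoxy alkene would be an enol ether and would bond through the wrong carbon. With boron on the alkene, the boron-bearing carbon attacks C4 and the charge moves to the benzylic carbon (cation 13), which the ring A phenol then captures. No other disconnection of ring C delivers both ring bonds and both permanent stereocentres from two achiral pieces. The forward reaction must control the face of the alkene with a chiral counter-anion and must keep the boron.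

**11 from 8 and 9; 8 from 6; 6 from 5.** The C=C bond of 11 is cut to aldehyde 8 and the one-carbon bis-boron reagent 9, which after deprotonation to 10 gives the E alkene directly. The formyl group of 8 is removed to give arene 6, whose most activated position (para to methoxy, ortho to benzyloxy) is the one required. The benzyl groups are removed to give hydroquinone 5.

**4 from 2 and 3; 2 from 1.** The acetal is cut back to salicylaldehyde 2 and orthoester 3. The formyl group of 2 is removed to give phenol 1, whose two ortho positions are equivalent and whose para position is blocked, so ortho-formylation can give only 2.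

## Alternatives that were turned down

**Alternative 1: ring B built on C2 by a Dötz benzannulation.** The disconnection removes three C–C bonds of ring B (C5'–C6', C1'–C2', C2'–C3'). That leaves (2R,3R)-2-ethynyl-3,5,6,7-tetramethoxychroman-4-one A1 and the zerovalent chromium Fischer carbene (CO)5Cr=C(OMe)C(OMe)=CH2 A2. In the forward step the alkyne inserts into the carbene, CO inserts, and electrocyclisation and tautomerisation give the phenol (2R,3R)-2-(2-hydroxy-4,5-dimethoxyphenyl)-3,5,6,7-tetramethoxychroman-4-one A3.
- For it: the oxygen pattern of ring B is programmed by the reagents, the terminal alkyne places the chromanyl group next to the new hydroxyl, and ring B needs no protecting groups. On these points it is stronger than the chosen route, whose ring B needs two benzyl groups and a regioselective formylation.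
- Against it: the annulation does nothing for the stereochemical problem, since both stereocentres must already be present in A1. A1 is a propargylic aryl ether β to a ketone with an enolisable α-methoxy centre, and it has to survive heating with a stoichiometric chromium complex. A2 is a labile, non-standard carbene. In A3 the 5'-oxygen arrives as a methyl ether, so an oxidative demethylation and reduction sequence on ring B is still needed in the presence of five other methyl ethers.
- Comparison: the chosen route instead offers a key step that creates ring C and all stereocentres at once from pieces made in two or three steps each.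

**Alternative 2: Parham cyclisation at C4–C4a.** The disconnection cuts the aryl–carbonyl bond. The precursor is the open-chain Weinreb amide (2R,3R)-3-[2,5-bis(benzyloxy)-4-methoxyphenyl]-3-(2-bromo-3,4,5-trimethoxyphenoxy)-N,2-dimethoxy-N-methylpropanamide A4. Bromine–lithium exchange with n-BuLi and attack of the aryllithium on the amide carbonyl would give (2R,3R)-2-[2,5-bis(benzyloxy)-4-methoxyphenyl]-3,5,6,7-tetramethoxychroman-4-one A5, which is the same compound as 18.
- For it: ring C is closed directly at the ketone oxidation level, so only hydrogenolysis remains. On the end-game it is clearly stronger than the chosen route, which needs four steps between ring closure and 18.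
- Against it: the difficulty is moved into A4. Both stereocentres and the bond from a hindered ortho-bromophenol oxygen to a benzylic carbon must be made in the open chain. That carbon is flanked by an electron-rich aryl group, so the etherification will tend to ionise and lose configuration. In the key step the aryllithium sits six atoms from the acidic α-hydrogen of a β-aryloxy amide; proton transfer followed by expulsion of the phenoxide would destroy both stereocentres. The preparation of A4 (asymmetric oxidation, differentiation of two hydroxyls, etherification, amide formation) makes the route longer overall.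
- Comparison: the chosen route offers short access to simple achiral precursors and puts its risk into a single step.

**Alternative 3: ring-closing metathesis to a flav-3-ene, then dihydroxylation in the same pot.** The disconnection cuts C3=C4 and then the two C–O bonds at C3 and C4. The precursor is the diene 1,4-bis(benzyloxy)-2-{(1S)-1-[(2-ethenyl-3,4,5-trimethoxyphenyl)oxy]prop-2-en-1-yl}-5-methoxybenzene A6. The second-generation Grubbs catalyst RuCl2(=CHPh)(PCy3)(H2IMes) would close it to (S)-2-[2,5-bis(benzyloxy)-4-methoxyphenyl]-5,6,7-trimethoxy-2H-chromene A7. OsO4 with N-methylmorpholine N-oxide, added to the same flask, would then give (2R,3S,4S)-2-[2,5-bis(benzyloxy)-4-methoxyphenyl]-5,6,7-trimethoxychromane-3,4-diol A8 by attack anti to the C2 aryl group.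
- For it: both reactions are well known, and the facial selectivity at C3 is substrate-controlled and reliable. On precedent and on diastereocontrol at C3 it is stronger than the chosen route.
- Against it: C2 must be set beforehand in A6. Its ether is both allylic and benzylic to a trialkoxyphenyl ring, so it can only be made by substitutions that tend to ionise (loss of configuration, allylic transposition). It is also an aryl allyl ether with a free ortho position, which invites Claisen rearrangement. The styrene of ring A is flanked by two ortho substituents, which slows metathesis. A7 can racemise through electrocyclic ring opening. After A8 the two secondary hydroxyls still have to be told apart, and the C3 hydroxyl would have to be methylated next to a ketone or selectively in the presence of the C4 hydroxyl.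
- Comparison: the chosen route delivers C3 and C4 already differentiated (boron against methoxy), so the methylation can be done with strong base, and it needs no separate asymmetric step for C2.

Key step: step 6

Assumption: the enantiomer of the catalyst is chosen so that it gives 14 as drawn, and 14 is drawn as its 3,4-trans isomer although either C4 epimer serves, because C4 becomes the carbonyl carbon.

## Route

Step 1
Reactants: 1 3,4,5-trimethoxyphenol
Product: 2 6-hydroxy-2,3,4-trimethoxybenzaldehyde
Conditions: MgCl2, Et3N, (CH2O)n, MeCN, reflux; then aq. HCl
Reagents that add atoms: paraformaldehyde (as formaldehyde) C=O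
Why: Magnesium-mediated ortho-formylation of a phenol (Casnati–Skattebøl); the magnesium phenoxide directs formaldehyde to the ortho carbon and a second formaldehyde oxidises the benzylic alkoxide, and since both ortho positions of 1 are equivalent and the para position is blocked, only 2 can form.

Step 2
Reactants: 2 6-hydroxy-2,3,4-trimethoxybenzaldehyde; 3 trimethyl orthoformate
Product: 4 2-(dimethoxymethyl)-3,4,5-trimethoxyphenol
Conditions: 3 (neat, excess), cat. pyridinium p-toluenesulfonate, rt; then Et3N, evaporation
Reagents that add atoms: none
Why: Acid-catalysed acetalisation driven by the orthoester, which is converted to methyl formate; the acetal is quenched with base before concentration and should be used without chromatography, because the electron-rich ring makes it ionise easily.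

Step 3
Reactants: 5 methoxyhydroquinone (2-methoxybenzene-1,4-diol)
Product: 6 1,4-bis(benzyloxy)-2-methoxybenzene
Conditions: BnBr, K2CO3, DMF, rt, under N2
Reagents that add atoms: benzyl bromide BrCc1ccccc1
Why: Williamson ether synthesis on both phenols; exclusion of air keeps the hydroquinone from oxidising before it is alkylated.

Step 4
Reactants: 6 1,4-bis(benzyloxy)-2-methoxybenzene
Product: 8 2,5-bis(benzyloxy)-4-methoxybenzaldehyde, via aryl iminium chloride 7 (not isolated)
Conditions: POCl3, DMF, 0 °C → 60 °C; then H2O
Reagents that add atoms: N,N-dimethylformamide CN(C)C=O; water O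
Why: Vilsmeier–Haack formylation; the position para to the methoxy group and ortho to a benzyloxy group is the only one activated by two donors and not flanked by two substituents, as in the formylation of 1,2,4-trialkoxybenzenes, and benzyl ethers tolerate the reagent.

Step 5
Reactants: 8 2,5-bis(benzyloxy)-4-methoxybenzaldehyde; 9 bis[(pinacolato)boryl]methane
Product: 11 (E)-2-{2-[2,5-bis(benzyloxy)-4-methoxyphenyl]ethenyl}-4,4,5,5-tetramethyl-1,3,2-dioxaborolane, via lithiated bis(pinacolboryl)methane 10 (not isolated)
Conditions: 9, lithium 2,2,6,6-tetramethylpiperidide (from 2,2,6,6-tetramethylpiperidine and n-BuLi), THF, 0 °C; then 8, −78 °C → rt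
Reagents that add atoms: none
Why: Boron–Wittig olefination; the α-boryl carbanion 10 adds to the aldehyde and syn-elimination of the boron–oxygen pair gives the trans-alkenyl boronate, the E selectivity being characteristic of this reaction with aldehydes.

Step 6
Reactants: 4 2-(dimethoxymethyl)-3,4,5-trimethoxyphenol; 11 (E)-2-{2-[2,5-bis(benzyloxy)-4-methoxyphenyl]ethenyl}-4,4,5,5-tetramethyl-1,3,2-dioxaborolane
Product: 14 (2S,3S,4S)-2-[2,5-bis(benzyloxy)-4-methoxyphenyl]-4,5,6,7-tetramethoxy-3-(4,4,5,5-tetramethyl-1,3,2-dioxaborolan-2-yl)chromane, via oxocarbenium ion 12 (not isolated), via benzylic cation 13 (not isolated)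
Conditions: imidodiphosphorimidate acid HN[P(=NTf)(O2R*)]2 (5 mol %, enantiomer giving 14; O2R* = 3,3'-bis[3,5-bis(trifluoromethyl)phenyl]-1,1'-binaphthalene-2,2'-diolate, Tf = SO2CF3), 5 Å molecular sieves, CHCl3, −40 °C, slow addition of 4
Reagents that add atoms: none
Why: Proposed new method: the confined acid protonates a methoxy group of 4 and expels methanol, giving oxocarbenium ion 12 (an O-protonated ortho-quinone methide with a methoxy group on the methide carbon) as a tight ion pair with the chiral anion; the alkene of 11 attacks the cationic carbon through its boron-bearing carbon, because the charge then arrives at the benzylic carbon, where the ortho- and para-alkoxy groups of ring B and the adjacent C–B bond stabilise it (cation 13, C3–C4 formed). The phenol oxygen of ring A then captures 13 in a 6-exo-trig closure (exo with respect to the quinoid C2=C1' bond of the cation), forming O1–C2 and closing ring C, and the proton returns to the anion, so the whole is a stepwise polar hetero-[4+2] cycloaddition. The closest known reaction types are the acid-promoted [4+2] additions of salicylaldehyde acetal cations to styrenes that give 4-alkoxyflavans, and chiral Brønsted acid-catalysed ortho-quinone methide cycloadditions; an alkenyl boronate that keeps its boron as the two-carbon partner has not been shown. C3 is set by the alkene face that is attacked and is the centre the chiral anion has to control; C2 follows from it because ring closure is faster than rotation about C2–C3 and places the aryl group equatorial and trans to boron, which is also the thermodynamic outcome. C4 is set by the face of 12 that is attacked and may equilibrate by re-ionisation, which is harmless because C4 ends as the carbonyl carbon. The regiochemistry needed (boron on C3, aryl on C2) is secured by the donor-substituted ring B together with the β-boron effect, the opposite of what a 3-methoxy alkene would give. Retention of boron is secured by the intramolecular phenol being a faster trap for 13 than any external nucleophile, by the low Lewis acidity of the pinacol ester and by the sieves that take up methanol, and slow addition of 4 keeps 12 dilute and suppresses Friedel–Crafts self-condensation at C8.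

Step 7
Reactants: 14 (2S,3S,4S)-2-[2,5-bis(benzyloxy)-4-methoxyphenyl]-4,5,6,7-tetramethoxy-3-(4,4,5,5-tetramethyl-1,3,2-dioxaborolan-2-yl)chromane
Product: 15 (2R,3S,4R)-2-[2,5-bis(benzyloxy)-4-methoxyphenyl]-4,5,6,7-tetramethoxychroman-3-ol
Conditions: NaBO3·4H2O, THF/H2O, rt
Reagents that add atoms: sodium perborate [Na+].[Na+].O[B-]1(O)OO[B-](O)(O)OO1
Why: Oxidation of a secondary alkyl boronic ester by 1,2-migration of carbon from boron to oxygen with retention, so the C3 oxygen takes the place and configuration of boron (only the descriptors change); the mild, weakly basic perborate is chosen so that migration outruns β-elimination towards O1 or the C4 methoxy group, as in the hydroboration–oxidation route to flavan-3-ols.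

Step 8
Reactants: 15 (2R,3S,4R)-2-[2,5-bis(benzyloxy)-4-methoxyphenyl]-4,5,6,7-tetramethoxychroman-3-ol
Product: 16 (2R,3S,4R)-2-[2,5-bis(benzyloxy)-4-methoxyphenyl]-3,4,5,6,7-pentamethoxychromane
Conditions: NaH, MeI, THF/DMF, 0 °C → rt
Reagents that add atoms: iodomethane CI
Why: Williamson methylation of the secondary alcohol; at this stage the molecule has no ketone and no acidic C–H, so the strong base cannot epimerise C2 or C3 or open ring C.

Step 9
Reactants: 16 (2R,3S,4R)-2-[2,5-bis(benzyloxy)-4-methoxyphenyl]-3,4,5,6,7-pentamethoxychromane
Product: 17 (2R,3S)-2-[2,5-bis(benzyloxy)-4-methoxyphenyl]-3,5,6,7-tetramethoxychroman-4-ol (mixture of C4 epimers)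
Conditions: 0.1 M aq. HCl, THF, 0 °C → rt; then aq. NaHCO3
Reagents that add atoms: water O
Why: Acid-catalysed solvolysis of a benzylic methyl ether; the C4 cation is stabilised by O1 and the C5 and C7 methoxy groups and is captured by the large excess of water, as in the C4 exchange chemistry of flavan-3,4-diol derivatives, while the C3 methyl ether and the benzyl ethers cannot ionise under these conditions.

Step 10
Reactants: 17 (2R,3S)-2-[2,5-bis(benzyloxy)-4-methoxyphenyl]-3,5,6,7-tetramethoxychroman-4-ol
Product: 18 (2R,3R)-2-[2,5-bis(benzyloxy)-4-methoxyphenyl]-3,5,6,7-tetramethoxychroman-4-one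
Conditions: Dess–Martin periodinane, NaHCO3, CH2Cl2, 0 °C → rt
Reagents that add atoms: none
Why: Dess–Martin oxidation of a secondary benzylic alcohol; both C4 epimers converge on the ketone, and the buffered, non-basic conditions leave the C3 centre and the C2–O1 bond untouched (C3 becomes R only because the priorities change).

Step 11
Reactants: 18 (2R,3R)-2-[2,5-bis(benzyloxy)-4-methoxyphenyl]-3,5,6,7-tetramethoxychroman-4-one
Product: 19 (2R,3R)-2-(2,5-dihydroxy-4-methoxyphenyl)-3,5,6,7-tetramethoxychroman-4-one
Conditions: H2 (1 atm), 10% Pd/C, EtOAc, rt; filtration and evaporation under Ar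
Reagents that add atoms: none
Why: Hydrogenolysis of two aryl benzyl ethers, the standard unmasking of benzyl-protected flavanones; methyl ethers and the stereocentres are not affected, and handling under argon protects the hydroquinone.

## Compound list

1 | 3,4,5-trimethoxyphenol | COc1cc(O)cc(OC)c1OC | starting material
2 | 6-hydroxy-2,3,4-trimethoxybenzaldehyde | COc1cc(O)c(C=O)c(OC)c1OC | intermediate
3 | trimethyl orthoformate | COC(OC)OC | starting material
4 | 2-(dimethoxymethyl)-3,4,5-trimethoxyphenol | COC(OC)c1c(O)cc(OC)c(OC)c1OC | intermediate
5 | methoxyhydroquinone (2-methoxybenzene-1,4-diol) | COc1cc(O)ccc1O | starting material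
6 | 1,4-bis(benzyloxy)-2-methoxybenzene | COc1cc(OCc2ccccc2)ccc1OCc1ccccc1 | intermediate
7 | N-{[2,5-bis(benzyloxy)-4-methoxyphenyl]methylidene}-N-methylmethanaminium chloride (aryl iminium chloride) | COc1cc(OCc2ccccc2)c(C=[N+](C)C)cc1OCc1ccccc1.[Cl-] | intermediate (not isolated)
8 | 2,5-bis(benzyloxy)-4-methoxybenzaldehyde | COc1cc(OCc2ccccc2)c(C=O)cc1OCc1ccccc1 | intermediate
9 | bis[(pinacolato)boryl]methane | CC1(C)OB(CB2OC(C)(C)C(C)(C)O2)OC1(C)C | starting material
10 | lithiated bis(pinacolboryl)methane | [Li]C(B1OC(C)(C)C(C)(C)O1)B1OC(C)(C)C(C)(C)O1 | intermediate (not isolated)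
11 | (E)-2-{2-[2,5-bis(benzyloxy)-4-methoxyphenyl]ethenyl}-4,4,5,5-tetramethyl-1,3,2-dioxaborolane | COc1cc(OCc2ccccc2)c(/C=C/B2OC(C)(C)C(C)(C)O2)cc1OCc1ccccc1 | intermediate
12 | (6-hydroxy-2,3,4-trimethoxyphenyl)methylidene(methyl)oxonium (oxocarbenium ion, O-protonated ortho-quinone methide) | C[O+]=Cc1c(O)cc(OC)c(OC)c1OC | intermediate (not isolated)
13 | open-chain benzylic cation: 1-[2,5-bis(benzyloxy)-4-methoxyphenyl]-3-(6-hydroxy-2,3,4-trimethoxyphenyl)-3-methoxy-2-(pinacolboryl)propan-1-ylium, with C3 and C4 (chroman numbering) configured as in 14 | COc1cc(OCc2ccccc2)c([CH+][C@@H](B2OC(C)(C)C(C)(C)O2)[C@H](OC)c2c(O)cc(OC)c(OC)c2OC)cc1OCc1ccccc1 | intermediate (not isolated)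
14 | (2S,3S,4S)-2-[2,5-bis(benzyloxy)-4-methoxyphenyl]-4,5,6,7-tetramethoxy-3-(4,4,5,5-tetramethyl-1,3,2-dioxaborolan-2-yl)chromane (2,3-trans, 3,4-trans) | COc1cc(OCc2ccccc2)c([C@H]2Oc3cc(OC)c(OC)c(OC)c3[C@@H](OC)[C@@H]2B2OC(C)(C)C(C)(C)O2)cc1OCc1ccccc1 | intermediate
15 | (2R,3S,4R)-2-[2,5-bis(benzyloxy)-4-methoxyphenyl]-4,5,6,7-tetramethoxychroman-3-ol | COc1cc(OCc2ccccc2)c([C@H]2Oc3cc(OC)c(OC)c(OC)c3[C@@H](OC)[C@@H]2O)cc1OCc1ccccc1 | intermediate
16 | (2R,3S,4R)-2-[2,5-bis(benzyloxy)-4-methoxyphenyl]-3,4,5,6,7-pentamethoxychromane | COc1cc(OCc2ccccc2)c([C@H]2Oc3cc(OC)c(OC)c(OC)c3[C@@H](OC)[C@@H]2OC)cc1OCc1ccccc1 | intermediate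
17 | (2R,3S)-2-[2,5-bis(benzyloxy)-4-methoxyphenyl]-3,5,6,7-tetramethoxychroman-4-ol (C4 epimers) | COc1cc(OCc2ccccc2)c([C@H]2Oc3cc(OC)c(OC)c(OC)c3C(O)[C@@H]2OC)cc1OCc1ccccc1 | intermediate
18 | (2R,3R)-2-[2,5-bis(benzyloxy)-4-methoxyphenyl]-3,5,6,7-tetramethoxychroman-4-one | COc1cc(OCc2ccccc2)c([C@H]2Oc3cc(OC)c(OC)c(OC)c3C(=O)[C@@H]2OC)cc1OCc1ccccc1 | intermediate
19 | (2R,3R)-2-(2,5-dihydroxy-4-methoxyphenyl)-3,5,6,7-tetramethoxychroman-4-one | COc1cc(O)c([C@H]2Oc3cc(OC)c(OC)c(OC)c3C(=O)[C@@H]2OC)cc1O | target

## Step count and least certain steps

Total step count: 11. Longest linear sequence: 9 steps (steps 3 to 11, from 5); the ring A branch (steps 1 and 2) joins at step 6.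

**Step 6 (key step, new method).**
- What may go wrong: loss of boron from cation 13, or protodeboronation of 11 by the strong acid, would turn the cycloaddition into a deborylative alkenylation. The counter-anion may discriminate the two alkene faces only weakly, because the alkene is held in the catalyst pocket by non-covalent contacts alone. Friedel–Crafts self-condensation of 12 through the nucleophilic C8 position is a third risk.
- Fallback (known chemistry), from 1 and 8, returning at 18: Friedel–Crafts acetylation of 1 (AcOH, BF3·OEt2, heat) should give 1-(6-hydroxy-2,3,4-trimethoxyphenyl)ethan-1-one F1. Protection with MOMCl and i-Pr2NEt should give 1-[6-(methoxymethoxy)-2,3,4-trimethoxyphenyl]ethan-1-one F2. Claisen–Schmidt condensation of F2 with 8 (KOH, EtOH) should give (E)-3-[2,5-bis(benzyloxy)-4-methoxyphenyl]-1-[6-(methoxymethoxy)-2,3,4-trimethoxyphenyl]prop-2-en-1-one F3. Juliá–Colonna epoxidation (poly-L-leucine, urea–H2O2, DBU, THF) should give {(2R,3S)-3-[2,5-bis(benzyloxy)-4-methoxyphenyl]oxiran-2-yl}[6-(methoxymethoxy)-2,3,4-trimethoxyphenyl]methanone F4. HCl in MeOH then removes the methoxymethyl group, and the freed phenol opens the epoxide at the benzylic carbon with inversion to give (2R,3R)-2-[2,5-bis(benzyloxy)-4-methoxyphenyl]-3-hydroxy-5,6,7-trimethoxychroman-4-one F5. The C3–O bond is never broken, so C3 keeps the configuration of the epoxide, and the trans isomer is the thermodynamic one. Non-basic methylation of F5 (MeI, Ag2O) returns to 18.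

**Step 9 (solvolysis of the C4 methyl ether).**
- What may go wrong: the C4 cation may lose the C3 hydrogen instead of taking up water, which leads through an enol ether to the flavan-3-one. It may also alkylate C8 of a second molecule, or the C2–O1 bond may ionise alongside. All of these drain material on prolonged exposure.
- Fallback, from 16, returning at 18: oxidative cleavage of the benzylic methyl ether with DDQ in CH2Cl2/pH 7 buffer. Hydride abstraction from C4–H gives the conjugated methoxy-oxocarbenium ion, and water converts it to the ketone with loss of methanol. This replaces the hydrolytic C–O cleavage by a hydride abstraction, merges steps 9 and 10, and makes no new compound (F0).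

**Step 2 (acetal formation).**
- What may go wrong: acetalisation may stay incomplete because the aldehyde is a hydrogen-bonded vinylogous ester. The free-phenol acetal may revert to 2 or lose methanol to a quinone methide during concentration.
- Fallback, from 2, returning at 4: acetylation (Ac2O, pyridine) should give 2-formyl-3,4,5-trimethoxyphenyl acetate F6. Acetalisation with 3 (cat. pyridinium p-toluenesulfonate) should give 2-(dimethoxymethyl)-3,4,5-trimethoxyphenyl acetate F7, which has no free phenol and can be purified. Methanolysis of the acetate with K2CO3 in MeOH at 0 °C, conditions under which an acetal cannot ionise, releases 4 immediately before use.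

**Step 11 (hydrogenolysis).**
- What may go wrong: hydrogenolytic opening of ring C at the benzylic C2–O1 bond, which the electron-rich ring B activates; reduction of the ketone; oxidation of the hydroquinone during isolation.
- Fallback, from 18, returning at 19: non-reductive debenzylation with BCl3 and pentamethylbenzene as cation scavenger in CH2Cl2 at −78 °C. At that temperature the aryl benzyl ethers should cleave well before chelation-assisted loss of the C5 methyl group sets in. No new compound is made (F0).

## Further compounds

F1 | step 6 | 1-(6-hydroxy-2,3,4-trimethoxyphenyl)ethan-1-one | CC(=O)c1c(O)cc(OC)c(OC)c1OC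
F2 | step 6 | 1-[6-(methoxymethoxy)-2,3,4-trimethoxyphenyl]ethan-1-one | CC(=O)c1c(OCOC)cc(OC)c(OC)c1OC
F3 | step 6 | (E)-3-[2,5-bis(benzyloxy)-4-methoxyphenyl]-1-[6-(methoxymethoxy)-2,3,4-trimethoxyphenyl]prop-2-en-1-one | COCOc1cc(OC)c(OC)c(OC)c1C(=O)/C=C/c1cc(OCc2ccccc2)c(OC)cc1OCc1ccccc1
F4 | step 6 | {(2R,3S)-3-[2,5-bis(benzyloxy)-4-methoxyphenyl]oxiran-2-yl}[6-(methoxymethoxy)-2,3,4-trimethoxyphenyl]methanone | COCOc1cc(OC)c(OC)c(OC)c1C(=O)[C@@H]1O[C@H]1c1cc(OCc2ccccc2)c(OC)cc1OCc1ccccc1
F5 | step 6 | (2R,3R)-2-[2,5-bis(benzyloxy)-4-methoxyphenyl]-3-hydroxy-5,6,7-trimethoxychroman-4-one | COc1cc(OCc2ccccc2)c([C@H]2Oc3cc(OC)c(OC)c(OC)c3C(=O)[C@@H]2O)cc1OCc1ccccc1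
F0 | step 9 | none | none
F6 | step 2 | 2-formyl-3,4,5-trimethoxyphenyl acetate | CC(=O)Oc1cc(OC)c(OC)c(OC)c1C=O
F7 | step 2 | 2-(dimethoxymethyl)-3,4,5-trimethoxyphenyl acetate | CC(=O)Oc1cc(OC)c(OC)c(OC)c1C(OC)OC
F0 | step 11 | none | none
A1 | alternative 1 | (2R,3R)-2-ethynyl-3,5,6,7-tetramethoxychroman-4-one | C#C[C@H]1Oc2cc(OC)c(OC)c(OC)c2C(=O)[C@@H]1OC
A2 | alternative 1 | pentacarbonyl[methoxy(1-methoxyethenyl)methylidene]chromium, (CO)5Cr=C(OMe)C(OMe)=CH2 | COC(=C)C(OC)=[Cr](=C=O)(=C=O)(=C=O)(=C=O)=C=O
A3 | alternative 1 | (2R,3R)-2-(2-hydroxy-4,5-dimethoxyphenyl)-3,5,6,7-tetramethoxychroman-4-one | COc1cc(O)c([C@H]2Oc3cc(OC)c(OC)c(OC)c3C(=O)[C@@H]2OC)cc1OC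
A4 | alternative 2 | (2R,3R)-3-[2,5-bis(benzyloxy)-4-methoxyphenyl]-3-(2-bromo-3,4,5-trimethoxyphenoxy)-N,2-dimethoxy-N-methylpropanamide | CON(C)C(=O)[C@H](OC)[C@H](Oc1cc(OC)c(OC)c(OC)c1Br)c1cc(OCc2ccccc2)c(OC)cc1OCc1ccccc1
A5 | alternative 2 | (2R,3R)-2-[2,5-bis(benzyloxy)-4-methoxyphenyl]-3,5,6,7-tetramethoxychroman-4-one (identical with 18) | COc1cc(OCc2ccccc2)c([C@H]2Oc3cc(OC)c(OC)c(OC)c3C(=O)[C@@H]2OC)cc1OCc1ccccc1
A6 | alternative 3 | 1,4-bis(benzyloxy)-2-{(1S)-1-[(2-ethenyl-3,4,5-trimethoxyphenyl)oxy]prop-2-en-1-yl}-5-methoxybenzene | C=C[C@H](Oc1cc(OC)c(OC)c(OC)c1C=C)c1cc(OCc2ccccc2)c(OC)cc1OCc1ccccc1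
A7 | alternative 3 | (S)-2-[2,5-bis(benzyloxy)-4-methoxyphenyl]-5,6,7-trimethoxy-2H-chromene | COc1cc(OCc2ccccc2)c([C@H]2Oc3cc(OC)c(OC)c(OC)c3C=C2)cc1OCc1ccccc1
A8 | alternative 3 | (2R,3S,4S)-2-[2,5-bis(benzyloxy)-4-methoxyphenyl]-5,6,7-trimethoxychromane-3,4-diol | COc1cc(OCc2ccccc2)c([C@H]2Oc3cc(OC)c(OC)c(OC)c3[C@H](O)[C@@H]2O)cc1OCc1ccccc1
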